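**Strategy.** Ring C is disconnected at the aryl ketone bond C4–C4a, which leads back to an open (S)-3-aryl-3-aryloxypropanoic acid. In that precursor, ring A is a 4-prenylphloroglucinol ether whose two free carbons (the future C4a and C8) are equivalent about the axis through C8a and C6. One intramolecular Friedel–Crafts acylation therefore closes the pyranone and can only give the 6-prenyl flavanone, never the 8-prenyl isomer. The C2 stereocentre is set beforehand by an iridium-catalysed enantioselective allylic etherification that joins the prenylphloroglucinol phenol to the chromenyl cinnamyl carbonate; hydroboration and oxidation then supply the acid.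

Key step: step 10

Remark: compounds 1, 7 and 13 are taken as catalogue chemicals, and the target is made as the (2S) enantiomer that its SMILES encodes.

**Step 1**
Reactants: 1 1,3-bis(methoxymethoxy)benzene; 2 1-bromo-3-methylbut-2-ene (prenyl bromide)
Product: 4 1,3-bis(methoxymethoxy)-2-(3-methylbut-2-en-1-yl)benzene, via aryllithium 3 (not isolated)
Conditions: n-BuLi (1.1 equiv), THF, 0 °C; then CuI (0.1 equiv), 2, −78 °C → rt
Reagents that add atoms: n-butyllithium, [Li]CCCC (lithium of 3 only)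
Why: Directed ortho-metalation, in which the two methoxymethoxy groups direct n-BuLi to the carbon between them, followed by copper-assisted SN2 alkylation of aryllithium 3 that keeps the prenyl group linear.

**Step 2**
Reactants: 4 1,3-bis(methoxymethoxy)-2-(3-methylbut-2-en-1-yl)benzene
Product: 6 3,5-bis(methoxymethoxy)-4-(3-methylbut-2-en-1-yl)phenol, via arylboronic pinacol ester 5 (not isolated)
Conditions: [Ir(OMe)(cod)]2 (1.5 mol%), 4,4'-di-tert-butyl-2,2'-bipyridine (3 mol%), B2pin2 (1.0 equiv), THF, 60 °C; then NaOH (aq), H2O2, 0 °C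
Reagents that add atoms: bis(pinacolato)diboron, CC1(C)OB(OC1(C)C)B1OC(C)(C)C(C)(C)O1 (boryl group of 5 only); hydrogen peroxide, OO (phenol oxygen)
Why: Sterically controlled iridium-catalysed aromatic C–H borylation should attack the only ring C–H without an ortho substituent (para to the prenyl group, whose trisubstituted alkene reacts far more slowly), and alkaline peroxide oxidation of the C–B bond gives the phenol in the same flask.

**Step 3**
Reactants: 7 5-bromo-2,4-dihydroxybenzaldehyde; 8 2-methylbut-3-en-2-ol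
Product: 10 7-hydroxy-2,2-dimethyl-2H-chromene-6-carbaldehyde, via E-allylic alcohol 9 (not isolated)
Conditions: Pd(OAc)2 (5 mol%), P(o-tol)3 (10 mol%), Et3N, DMF, 110 °C; then TsOH·H2O (10 mol%), toluene, 80 °C
Reagents that add atoms: none
Why: Mizoroki–Heck arylation at the terminal alkene carbon gives tertiary allylic alcohol 9, which under acid ionises to an ortho-quinone-methide-type allyl cation and is captured by the neighbouring 4-OH; the position of the bromine allows only the linear chromene.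

**Step 4**
Reactants: 10 7-hydroxy-2,2-dimethyl-2H-chromene-6-carbaldehyde
Product: 11 7-(methoxymethoxy)-2,2-dimethyl-2H-chromene-6-carbaldehyde
Conditions: MOMCl (1.5 equiv), iPr2NEt, CH2Cl2, 0 °C → rt
Reagents that add atoms: chloromethyl methyl ether, COCCl
Why: Williamson-type O-alkylation of the chelated phenol by the oxocarbenium-forming chloride gives the MOM ether.

**Step 5**
Reactants: 11 7-(methoxymethoxy)-2,2-dimethyl-2H-chromene-6-carbaldehyde
Product: 12 6-ethenyl-7-(methoxymethoxy)-2,2-dimethyl-2H-chromene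
Conditions: Ph3PCH3Br, KOt-Bu, THF, 0 °C → rt
Reagents that add atoms: methyltriphenylphosphonium bromide, C[P+](c1ccccc1)(c1ccccc1)c1ccccc1.[Br-]
Why: Wittig methylenation of the aromatic aldehyde by the unstabilised ylide.

**Step 6**
Reactants: 12 6-ethenyl-7-(methoxymethoxy)-2,2-dimethyl-2H-chromene; 13 methyl prop-2-en-1-yl carbonate (allyl methyl carbonate)
Product: 14 (2E)-3-[7-(methoxymethoxy)-2,2-dimethyl-2H-chromen-6-yl]prop-2-en-1-yl methyl carbonate
Conditions: 13 (3 equiv), second-generation Hoveyda–Grubbs catalyst RuCl2(H2IMes)(=CH–C6H4-2-OiPr) (5 mol%), CH2Cl2, 40 °C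
Reagents that add atoms: none
Why: Olefin cross-metathesis of the styrene with the allylic carbonate, with loss of ethene, should favour the E isomer, while the hindered ring alkene of the chromene (cis-disubstituted, next to a quaternary carbon) stays out.

**Step 7**
Reactants: 6 3,5-bis(methoxymethoxy)-4-(3-methylbut-2-en-1-yl)phenol; 14 (2E)-3-[7-(methoxymethoxy)-2,2-dimethyl-2H-chromen-6-yl]prop-2-en-1-yl methyl carbonate
Product: 16 6-{(1S)-1-[3,5-bis(methoxymethoxy)-4-(3-methylbut-2-en-1-yl)phenoxy]prop-2-en-1-yl}-7-(methoxymethoxy)-2,2-dimethyl-2H-chromene, via lithium phenolate 15 (not isolated)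
Conditions: 6, n-BuLi (1.0 equiv), THF, 0 °C; then 14 (1.1 equiv), [Ir(cod)Cl]2 (2 mol%), O,O'-[(S)-1,1'-binaphthyl-2,2'-diyl] N,N-bis[(S)-1-(2-methoxyphenyl)ethyl]phosphoramidite (4 mol%, pre-activated with n-PrNH2), THF, rt
Reagents that add atoms: n-butyllithium, [Li]CCCC (lithium of 15 only)
Why: Iridium-catalysed asymmetric allylic etherification through a (π-allyl)iridium complex, in which the phenolate attacks the aryl-bearing allyl terminus to give the branched ether; the C2 stereocentre is set by the chiral phosphoramidite, whose (Sa,S,S) enantiomer is expected to give the S ether (the mirror-image ligand would be used if the sense proved opposite).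

**Step 8**
Reactants: 16 6-{(1S)-1-[3,5-bis(methoxymethoxy)-4-(3-methylbut-2-en-1-yl)phenoxy]prop-2-en-1-yl}-7-(methoxymethoxy)-2,2-dimethyl-2H-chromene
Product: 18 (3S)-3-[3,5-bis(methoxymethoxy)-4-(3-methylbut-2-en-1-yl)phenoxy]-3-[7-(methoxymethoxy)-2,2-dimethyl-2H-chromen-6-yl]propan-1-ol, via alkylborane 17 (not isolated)
Conditions: 9-BBN (1.5 equiv), THF, 0 °C → rt; then NaOH (aq), H2O2, 0 °C
Reagents that add atoms: 9-borabicyclo[3.3.1]nonane, B1C2CCCC1CCC2 (boron unit of 17 only); hydrogen peroxide, OO (hydroxyl oxygen)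
Why: Anti-Markovnikov hydroboration with the bulky borane should be selective for the monosubstituted vinyl group over the trisubstituted prenyl and the hindered chromene alkenes, and oxidation of the C–B bond gives the primary alcohol without touching C2.

**Step 9**
Reactants: 18 (3S)-3-[3,5-bis(methoxymethoxy)-4-(3-methylbut-2-en-1-yl)phenoxy]-3-[7-(methoxymethoxy)-2,2-dimethyl-2H-chromen-6-yl]propan-1-ol
Product: 20 (3S)-3-[3,5-bis(methoxymethoxy)-4-(3-methylbut-2-en-1-yl)phenoxy]-3-[7-(methoxymethoxy)-2,2-dimethyl-2H-chromen-6-yl]propanoic acid, via aldehyde 19 (not isolated)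
Conditions: TEMPO (0.2 equiv), PhI(OAc)2 (2.5 equiv), MeCN/H2O (1:1), rt
Reagents that add atoms: water, O
Why: Nitroxyl-catalysed oxidation with the hypervalent iodine co-oxidant takes the primary alcohol through aldehyde 19 and its hydrate to the acid under nearly neutral conditions that should leave the alkenes, the acetals and C2 untouched.

**Step 10**
Reactants: 20 (3S)-3-[3,5-bis(methoxymethoxy)-4-(3-methylbut-2-en-1-yl)phenoxy]-3-[7-(methoxymethoxy)-2,2-dimethyl-2H-chromen-6-yl]propanoic acid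
Product: 22 (2S)-5,7-bis(methoxymethoxy)-2-[7-(methoxymethoxy)-2,2-dimethyl-2H-chromen-6-yl]-6-(3-methylbut-2-en-1-yl)-2,3-dihydro-4H-chromen-4-one, via mixed trifluoroacetic anhydride 21 (not isolated)
Conditions: (CF3CO)2O (1.3 equiv), CH2Cl2 (0.02 M), −40 → 0 °C; aq. NaHCO3 quench
Reagents that add atoms: trifluoroacetic anhydride, O=C(OC(=O)C(F)(F)F)C(F)(F)F (trifluoroacetyl group of 21 only)
Why: Trifluoroacetic anhydride converts the acid into mixed anhydride 21, whose acyl carbon (C4) is attacked by ring A at C4a, a carbon ortho to O1, ortho to the C5 oxygen and para to the C7 oxygen, and loss of trifluoroacetate and a proton restores the arene. The closest known reaction type is the intramolecular Friedel–Crafts acylation of 3-aryloxypropanoic acids to chroman-4-ones. Ring C closes in a 6-exo-trig mode, the arene carbon adding to a carbonyl whose C=O lies outside the new ring. No stereocentre is formed, and C2 should be carried through unchanged because no bond at C2 is broken and the step runs cold with only dilute trifluoroacetic acid present. The step needs regioselectivity between C4a and C8, which the substrate secures because the two carbons are equivalent by the local symmetry of the 4-prenylphloroglucinol ether, so only the 6-prenyl isomer can arise; attack by ring B at C6' would give a five-membered ketone at a carbon meta to both ring B oxygens and is not expected to compete.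

**Step 11**
Reactants: 22 (2S)-5,7-bis(methoxymethoxy)-2-[7-(methoxymethoxy)-2,2-dimethyl-2H-chromen-6-yl]-6-(3-methylbut-2-en-1-yl)-2,3-dihydro-4H-chromen-4-one
Product: 23 target
Conditions: HCl (1.25 M in MeOH), 0 °C → rt
Reagents that add atoms: none
Why: Acid-catalysed acetal exchange with methanol should remove the three MOM ethers (the chelated C5 ether first) under conditions too mild to protonate the prenyl or chromene alkenes or to ionise the C2–O1 bond, so the S configuration is kept.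

**Compound list**

1 | 1,3-bis(methoxymethoxy)benzene | COCOc1cccc(OCOC)c1 | starting material
2 | 1-bromo-3-methylbut-2-ene (prenyl bromide) | CC(C)=CCBr | starting material
3 | [2,6-bis(methoxymethoxy)phenyl]lithium | [Li]c1c(OCOC)cccc1OCOC | intermediate (not isolated)
4 | 1,3-bis(methoxymethoxy)-2-(3-methylbut-2-en-1-yl)benzene | CC(C)=CCc1c(OCOC)cccc1OCOC | intermediate
5 | 2-[3,5-bis(methoxymethoxy)-4-(3-methylbut-2-en-1-yl)phenyl]-4,4,5,5-tetramethyl-1,3,2-dioxaborolane | CC(C)=CCc1c(OCOC)cc(cc1OCOC)B1OC(C)(C)C(C)(C)O1 | intermediate (not isolated)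
6 | 3,5-bis(methoxymethoxy)-4-(3-methylbut-2-en-1-yl)phenol | CC(C)=CCc1c(OCOC)cc(O)cc1OCOC | intermediate
7 | 5-bromo-2,4-dihydroxybenzaldehyde | O=Cc1cc(Br)c(O)cc1O | starting material
8 | 2-methylbut-3-en-2-ol | C=CC(C)(C)O | starting material
9 | 2,4-dihydroxy-5-[(1E)-3-hydroxy-3-methylbut-1-en-1-yl]benzaldehyde | O=Cc1cc(/C=C/C(C)(C)O)c(O)cc1O | intermediate (not isolated)
10 | 7-hydroxy-2,2-dimethyl-2H-chromene-6-carbaldehyde | CC1(C)C=Cc2cc(C=O)c(O)cc2O1 | intermediate
11 | 7-(methoxymethoxy)-2,2-dimethyl-2H-chromene-6-carbaldehyde | COCOc1cc2OC(C)(C)C=Cc2cc1C=O | intermediate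
12 | 6-ethenyl-7-(methoxymethoxy)-2,2-dimethyl-2H-chromene | COCOc1cc2OC(C)(C)C=Cc2cc1C=C | intermediate
13 | methyl prop-2-en-1-yl carbonate (allyl methyl carbonate) | C=CCOC(=O)OC | starting material
14 | (2E)-3-[7-(methoxymethoxy)-2,2-dimethyl-2H-chromen-6-yl]prop-2-en-1-yl methyl carbonate | COC(=O)OC/C=C/c1cc2C=CC(C)(C)Oc2cc1OCOC | intermediate
15 | lithium 3,5-bis(methoxymethoxy)-4-(3-methylbut-2-en-1-yl)phenolate | [Li+].[O-]c1cc(OCOC)c(CC=C(C)C)c(OCOC)c1 | intermediate (not isolated)
16 | 6-{(1S)-1-[3,5-bis(methoxymethoxy)-4-(3-methylbut-2-en-1-yl)phenoxy]prop-2-en-1-yl}-7-(methoxymethoxy)-2,2-dimethyl-2H-chromene | C=C[C@@H](c1cc2C=CC(C)(C)Oc2cc1OCOC)Oc1cc(OCOC)c(CC=C(C)C)c(OCOC)c1 | intermediate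
17 | 9-{(3S)-3-[3,5-bis(methoxymethoxy)-4-(3-methylbut-2-en-1-yl)phenoxy]-3-[7-(methoxymethoxy)-2,2-dimethyl-2H-chromen-6-yl]propyl}-9-borabicyclo[3.3.1]nonane | B1(C2CCCC1CCC2)CC[C@@H](c1cc2C=CC(C)(C)Oc2cc1OCOC)Oc1cc(OCOC)c(CC=C(C)C)c(OCOC)c1 | intermediate (not isolated)
18 | (3S)-3-[3,5-bis(methoxymethoxy)-4-(3-methylbut-2-en-1-yl)phenoxy]-3-[7-(methoxymethoxy)-2,2-dimethyl-2H-chromen-6-yl]propan-1-ol | OCC[C@@H](c1cc2C=CC(C)(C)Oc2cc1OCOC)Oc1cc(OCOC)c(CC=C(C)C)c(OCOC)c1 | intermediate
19 | (3S)-3-[3,5-bis(methoxymethoxy)-4-(3-methylbut-2-en-1-yl)phenoxy]-3-[7-(methoxymethoxy)-2,2-dimethyl-2H-chromen-6-yl]propanal | O=CC[C@@H](c1cc2C=CC(C)(C)Oc2cc1OCOC)Oc1cc(OCOC)c(CC=C(C)C)c(OCOC)c1 | intermediate (not isolated)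
20 | (3S)-3-[3,5-bis(methoxymethoxy)-4-(3-methylbut-2-en-1-yl)phenoxy]-3-[7-(methoxymethoxy)-2,2-dimethyl-2H-chromen-6-yl]propanoic acid | OC(=O)C[C@@H](c1cc2C=CC(C)(C)Oc2cc1OCOC)Oc1cc(OCOC)c(CC=C(C)C)c(OCOC)c1 | intermediate
21 | (3S)-3-[3,5-bis(methoxymethoxy)-4-(3-methylbut-2-en-1-yl)phenoxy]-3-[7-(methoxymethoxy)-2,2-dimethyl-2H-chromen-6-yl]propanoic trifluoroacetic anhydride | O=C(OC(=O)C(F)(F)F)C[C@@H](c1cc2C=CC(C)(C)Oc2cc1OCOC)Oc1cc(OCOC)c(CC=C(C)C)c(OCOC)c1 | intermediate (not isolated)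
22 | (2S)-5,7-bis(methoxymethoxy)-2-[7-(methoxymethoxy)-2,2-dimethyl-2H-chromen-6-yl]-6-(3-methylbut-2-en-1-yl)-2,3-dihydro-4H-chromen-4-one | CC(C)=CCc1c(OCOC)cc2c(c1OCOC)C(=O)C[C@@H](c1cc3c(cc1OCOC)OC(C)(C)C=C3)O2 | intermediate
23 | (2S)-5,7-dihydroxy-2-(7-hydroxy-2,2-dimethyl-2H-chromen-6-yl)-6-(3-methylbut-2-en-1-yl)-2,3-dihydro-4H-chromen-4-one | CC(C)=CCc1c(O)cc2c(c1O)C(=O)C[C@@H](c1cc3c(cc1O)OC(C)(C)C=C3)O2 | target

**Total step count:** 11 steps. **Longest linear sequence:** 9 steps (steps 3 to 11, from 7).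

**Steps most likely to fail**

Step 10. The benzylic C2–O bond, activated by the ortho and para oxygens of ring B, may ionise under the acidic acylation conditions faster than the ring closes, which would erode the configuration at C2 or expel phenol 6 by elimination; partial loss of MOM groups may accompany this. The fallback reverses the polarity of the ring closure (Parham-type anionic cyclisation); it sets out from 6 and comes back at 22. Phenol 6 is brominated once at either of its two equivalent ortho carbons (NBS, CH2Cl2, −78 °C) to 2-bromo-3,5-bis(methoxymethoxy)-4-(3-methylbut-2-en-1-yl)phenol F1. F1 then takes the place of 6 in the chemistry of steps 7 to 9: its lithium phenolate F2 and carbonate 14 give the (S)-bromo allyl ether F3, hydroboration to the 9-BBN adduct F4 and oxidation give the bromo alcohol F5, and oxidation through the bromo aldehyde F6 gives the bromo acid F7. n-BuLi (2.2 equiv, THF, −100 → −20 °C) deprotonates the acid and exchanges bromine for lithium to give the aryllithium carboxylate F8, which adds to its own carboxylate to form the cyclic dilithium diolate F9; aqueous work-up releases 22.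

Step 7. The ortho-substituted, electron-rich cinnamyl carbonate may ionise slowly and with poor facial and branched selectivity, and the product ether may re-ionise, so that the enantiomeric purity drops and linear ether forms. The fallback builds the C2–O bond by copper-catalysed enantioselective propargylic etherification; it sets out from 11 (with 6) and comes back at 16. Ethynylmagnesium bromide adds to aldehyde 11 to give racemic 1-[7-(methoxymethoxy)-2,2-dimethyl-2H-chromen-6-yl]prop-2-yn-1-ol F10, which is acetylated (Ac2O, Et3N, DMAP) to the propargylic acetate F11. CuOTf·1/2C6H6 with a chiral 2,6-bis(4-phenyl-4,5-dihydrooxazol-2-yl)pyridine ligand and iPr2NEt couples F11 with phenol 6 through a copper allenylidene that converges both enantiomers of F11 into the (S)-aryl propargyl ether F12 (ligand enantiomer chosen accordingly). Semihydrogenation over Lindlar catalyst (Pd/CaCO3 poisoned with Pb(OAc)2, quinoline, H2) gives 16.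

Step 3. Oxidative addition into the electron-rich bromophenol may stall, and the quinone methide formed during cyclodehydration may oligomerise. The fallback installs the prenyl group first and closes the chromene by dehydrogenation; it sets out from 7 and comes back at 10. Migita–Kosugi–Stille coupling of 7 with tributyl(3-methylbut-2-en-1-yl)stannane (Pd(PPh3)4, DMF, 90 °C) gives 2,4-dihydroxy-5-(3-methylbut-2-en-1-yl)benzaldehyde F13. DDQ (benzene, 80 °C) dehydrogenates the ortho-prenylphenol to an ortho-quinone methide, which closes by oxa-6π-electrocyclisation to 10.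

**Further compounds**

F1 | step 10 | 2-bromo-3,5-bis(methoxymethoxy)-4-(3-methylbut-2-en-1-yl)phenol | CC(C)=CCc1c(OCOC)cc(O)c(Br)c1OCOC
F2 | step 10 | lithium 2-bromo-3,5-bis(methoxymethoxy)-4-(3-methylbut-2-en-1-yl)phenolate | [Li+].[O-]c1cc(OCOC)c(CC=C(C)C)c(OCOC)c1Br
F3 | step 10 | 6-{(1S)-1-[2-bromo-3,5-bis(methoxymethoxy)-4-(3-methylbut-2-en-1-yl)phenoxy]prop-2-en-1-yl}-7-(methoxymethoxy)-2,2-dimethyl-2H-chromene | C=C[C@@H](c1cc2C=CC(C)(C)Oc2cc1OCOC)Oc1cc(OCOC)c(CC=C(C)C)c(OCOC)c1Br
F4 | step 10 | 9-{(3S)-3-[2-bromo-3,5-bis(methoxymethoxy)-4-(3-methylbut-2-en-1-yl)phenoxy]-3-[7-(methoxymethoxy)-2,2-dimethyl-2H-chromen-6-yl]propyl}-9-borabicyclo[3.3.1]nonane | B1(C2CCCC1CCC2)CC[C@@H](c1cc2C=CC(C)(C)Oc2cc1OCOC)Oc1cc(OCOC)c(CC=C(C)C)c(OCOC)c1Br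
F5 | step 10 | (3S)-3-[2-bromo-3,5-bis(methoxymethoxy)-4-(3-methylbut-2-en-1-yl)phenoxy]-3-[7-(methoxymethoxy)-2,2-dimethyl-2H-chromen-6-yl]propan-1-ol | OCC[C@@H](c1cc2C=CC(C)(C)Oc2cc1OCOC)Oc1cc(OCOC)c(CC=C(C)C)c(OCOC)c1Br
F6 | step 10 | (3S)-3-[2-bromo-3,5-bis(methoxymethoxy)-4-(3-methylbut-2-en-1-yl)phenoxy]-3-[7-(methoxymethoxy)-2,2-dimethyl-2H-chromen-6-yl]propanal | O=CC[C@@H](c1cc2C=CC(C)(C)Oc2cc1OCOC)Oc1cc(OCOC)c(CC=C(C)C)c(OCOC)c1Br
F7 | step 10 | (3S)-3-[2-bromo-3,5-bis(methoxymethoxy)-4-(3-methylbut-2-en-1-yl)phenoxy]-3-[7-(methoxymethoxy)-2,2-dimethyl-2H-chromen-6-yl]propanoic acid | OC(=O)C[C@@H](c1cc2C=CC(C)(C)Oc2cc1OCOC)Oc1cc(OCOC)c(CC=C(C)C)c(OCOC)c1Br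
F8 | step 10 | lithium (3S)-3-[2-lithio-3,5-bis(methoxymethoxy)-4-(3-methylbut-2-en-1-yl)phenoxy]-3-[7-(methoxymethoxy)-2,2-dimethyl-2H-chromen-6-yl]propanoate | [Li+].[O-]C(=O)C[C@@H](c1cc2C=CC(C)(C)Oc2cc1OCOC)Oc1cc(OCOC)c(CC=C(C)C)c(OCOC)c1[Li]
F9 | step 10 | dilithium (2S)-5,7-bis(methoxymethoxy)-2-[7-(methoxymethoxy)-2,2-dimethyl-2H-chromen-6-yl]-6-(3-methylbut-2-en-1-yl)-2,3-dihydro-4H-chromene-4,4-diolate | [Li+].[Li+].[O-]C1([O-])C[C@@H](c3cc4C=CC(C)(C)Oc4cc3OCOC)Oc2cc(OCOC)c(CC=C(C)C)c(OCOC)c12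
F10 | step 7 | racemic 1-[7-(methoxymethoxy)-2,2-dimethyl-2H-chromen-6-yl]prop-2-yn-1-ol | C#CC(O)c1cc2C=CC(C)(C)Oc2cc1OCOC
F11 | step 7 | racemic 1-[7-(methoxymethoxy)-2,2-dimethyl-2H-chromen-6-yl]prop-2-yn-1-yl acetate | C#CC(OC(C)=O)c1cc2C=CC(C)(C)Oc2cc1OCOC
F12 | step 7 | 6-{(1S)-1-[3,5-bis(methoxymethoxy)-4-(3-methylbut-2-en-1-yl)phenoxy]prop-2-yn-1-yl}-7-(methoxymethoxy)-2,2-dimethyl-2H-chromene | C#C[C@@H](c1cc2C=CC(C)(C)Oc2cc1OCOC)Oc1cc(OCOC)c(CC=C(C)C)c(OCOC)c1
F13 | step 3 | 2,4-dihydroxy-5-(3-methylbut-2-en-1-yl)benzaldehyde | CC(C)=CCc1cc(C=O)c(O)cc1O
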